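**Retrosynthetic overview**

- Target 19 is the C5 aldehyde of (R)-δ-tocotrienol 17. The aldehyde is introduced last by ortho-formylation. Before that, the C5'–C6' bond of the side chain is made by alkylating geranyl phenyl sulfone 13 with allylic bromide 11, which comes from chromanol 8 by allylic oxidation.
- The strategy rests on the 6-hydroxychroman core. O1 sits on C8a, para to the C6 oxygen, and C4 sits on C4a, so ring B (dihydropyran) fused to ring A (arene) is the rearrangement isomer of a 1-oxaspiro[4.5]deca-6,9-dien-8-one in which O1 and C4 are on the same carbon. Chromanol 8 is therefore disconnected at C4–C4a to spirodienone 7.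
- Dienone 7 comes from para-alkylphenol 6 by oxidative spirocyclisation (O1–C bond). Phenol 6 comes from (R)-linalool 3 and aryl bromide 2 by hydroboration and Suzuki coupling (C4–aryl bond). Linalool supplies C2 with its configuration.
- Ring order: ring A is bought, the spiro tetrahydrofuran is closed in step 4, and ring B arises from it in step 5 by ring expansion with rearomatisation.

Key step: step 5

Assumption: (R)-(−)-linalool of high enantiomeric purity is used, and the two C5 epimers of spirodienone 7 are carried on together because the spiro carbon becomes planar in step 5.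

**Route**

Step 1
Reactants: 1 4-bromo-3-methylphenol
Product: 2 (4-bromo-3-methylphenoxy)tri(propan-2-yl)silane
Conditions: TIPSCl, imidazole, DMF, rt
Reagents that add atoms: chlorotri(propan-2-yl)silane (TIPSCl), CC(C)[Si](Cl)(C(C)C)C(C)C
Why: O-silylation of a phenol with a chlorosilane and imidazole is routine, and the bulky TIPS ether should survive the aqueous phosphate of step 2 while keeping a free phenoxide from slowing oxidative addition.

Step 2
Reactants: 3 (R)-linalool; 2 (4-bromo-3-methylphenoxy)tri(propan-2-yl)silane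
Product: 5 (3R)-3,7-dimethyl-1-{2-methyl-4-[tri(propan-2-yl)silyloxy]phenyl}oct-6-en-3-ol, via B-alkyl-9-BBN adduct 4 (not isolated)
Conditions: 9-BBN (1.3 equiv), THF, 0 °C to rt; then 2, Pd(OAc)2 (5 mol%), SPhos (10 mol%), aq. K3PO4, THF, 60 °C
Reagents that add atoms: none
Why: 9-BBN should hydroborate the monosubstituted vinyl group anti-Markovnikov much faster than it touches the trisubstituted alkene or the hindered tertiary hydroxyl (any borinate formed there is hydrolysed by the aqueous base), and the primary B-alkyl group is then transferred to the ortho-substituted aryl bromide in a B-alkyl Suzuki–Miyaura coupling, with the carbinol stereocentre of linalool untouched.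

Step 3
Reactants: 5 (3R)-3,7-dimethyl-1-{2-methyl-4-[tri(propan-2-yl)silyloxy]phenyl}oct-6-en-3-ol
Product: 6 4-[(3R)-3-hydroxy-3,7-dimethyloct-6-en-1-yl]-3-methylphenol
Conditions: TBAF, THF, 0 °C to rt; aqueous work-up
Reagents that add atoms: none
Why: Fluoride cleavage of the aryl silyl ether, driven by Si–F bond formation, should free the phenol without affecting the tertiary alcohol or the alkene.

Step 4
Reactants: 6 4-[(3R)-3-hydroxy-3,7-dimethyloct-6-en-1-yl]-3-methylphenol
Product: 7 (2R)-2,6-dimethyl-2-(4-methylpent-3-en-1-yl)-1-oxaspiro[4.5]deca-6,9-dien-8-one (both C5 epimers)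
Conditions: PhI(OAc)2 (1.1 equiv), CF3CH2OH, 0 °C
Reagents that add atoms: none
Why: This is a hypervalent iodine oxidative dearomatisation of a para-alkylphenol in which the tethered tertiary hydroxyl attacks the para carbon in a 5-exo spiroetherification, favoured by the weakly nucleophilic fluoroalcohol; the new spiro centre C5 forms without control, which does not matter because it is planarised in step 5.

Step 5
Reactants: 7 (2R)-2,6-dimethyl-2-(4-methylpent-3-en-1-yl)-1-oxaspiro[4.5]deca-6,9-dien-8-one
Product: 8 (2R)-2,8-dimethyl-2-(4-methylpent-3-en-1-yl)-3,4-dihydro-2H-chromen-6-ol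
Conditions: BF3·OEt2 (0.5 equiv), CH2Cl2, −40 to 0 °C; aq. NaHCO3
Reagents that add atoms: none
Why: BF3 binds the C8 carbonyl of the cross-conjugated dienone and turns the ring into a boron-oxy pentadienyl cation with positive character at C6 and C10, the two neighbours of the spiro carbon C5. The C5–C4 bond then shifts to the unsubstituted C10 (the future C4a), which enlarges the spiro tetrahydrofuran to the dihydropyran by a 1,2-alkyl shift and not by a cyclisation, and leaves the charge on C5 (the future C8a) as an oxocarbenium ion held by O1. Loss of the proton from C10 restores the benzene ring, so the step is a dienone–phenol rearrangement of the kind known for 4-alkoxy-4-alkylcyclohexadienones and oxaspirodienones. No stereocentre is made: the O1–C2 and C2–C3 bonds are never broken, so C2 keeps the configuration of (R)-linalool, and the spiro centre becomes planar, so both epimers of 7 should give the same product. The step needs carbon and not oxygen to migrate, and needs migration to C10 and not C6; the first is secured by the lone pair of O1, which stabilises the cation only when oxygen stays behind, and the second by the C6 methyl, since a shift to C6 gives a cation with no proton to lose and simply reverts. A Lewis acid at low temperature is chosen over a protic acid to spare the trisubstituted alkene and the tertiary ether.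

Step 6
Reactants: 8 (2R)-2,8-dimethyl-2-(4-methylpent-3-en-1-yl)-3,4-dihydro-2H-chromen-6-ol
Product: 9 tert-butyl{[(2R)-2,8-dimethyl-2-(4-methylpent-3-en-1-yl)-3,4-dihydro-2H-chromen-6-yl]oxy}dimethylsilane
Conditions: TBSCl, imidazole, DMF, rt
Reagents that add atoms: tert-butylchlorodimethylsilane (TBSCl), CC(C)(C)[Si](C)(C)Cl
Why: Silylation masks the oxidation-prone chromanol through the allylic oxidation, the carbanion alkylation and the hydride step, and it is removed later by fluoride without acid.

Step 7
Reactants: 9 tert-butyl{[(2R)-2,8-dimethyl-2-(4-methylpent-3-en-1-yl)-3,4-dihydro-2H-chromen-6-yl]oxy}dimethylsilane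
Product: 10 (2E)-5-[(2R)-6-{[tert-butyl(dimethyl)silyl]oxy}-2,8-dimethyl-3,4-dihydro-2H-chromen-2-yl]-2-methylpent-2-en-1-ol
Conditions: SeO2 (0.3 equiv), t-BuOOH (2.5 equiv), salicylic acid (cat.), CH2Cl2, 0 °C to rt
Reagents that add atoms: tert-butyl hydroperoxide, CC(C)(C)OO (terminal oxygen source); selenium dioxide, O=[Se]=O (catalytic oxygen carrier)
Why: In this Riley-type allylic oxidation the ene reaction and [2,3]-sigmatropic shift occur at the more substituted alkene terminus and on the methyl trans to the chain, so the (E)-allylic alcohol is expected, and conversion is stopped short of completion to limit over-oxidation.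

Step 8
Reactants: 10 (2E)-5-[(2R)-6-{[tert-butyl(dimethyl)silyl]oxy}-2,8-dimethyl-3,4-dihydro-2H-chromen-2-yl]-2-methylpent-2-en-1-ol
Product: 11 {[(2R)-2-[(3E)-5-bromo-4-methylpent-3-en-1-yl]-2,8-dimethyl-3,4-dihydro-2H-chromen-6-yl]oxy}(tert-butyl)dimethylsilane
Conditions: CBr4, PPh3, CH2Cl2, 0 °C
Reagents that add atoms: tetrabromomethane, BrC(Br)(Br)Br
Why: The Appel reaction converts the primary allylic alcohol to the bromide by SN2 displacement of the oxyphosphonium group under neutral conditions, which should preserve the alkene geometry and the silyl ether.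

Step 9
Reactants: 12 geranyl bromide
Product: 13 geranyl phenyl sulfone, {[(2E)-3,7-dimethylocta-2,6-dien-1-yl]sulfonyl}benzene
Conditions: PhSO2Na, DMF, rt
Reagents that add atoms: sodium benzenesulfinate (PhSO2Na), [Na+].[O-]S(=O)c1ccccc1
Why: S-Alkylation of the sulfinate by the primary allylic bromide (SN2) should give the sulfone with the 2E geometry retained.

Step 10
Reactants: 13 geranyl phenyl sulfone; 11 {[(2R)-2-[(3E)-5-bromo-4-methylpent-3-en-1-yl]-2,8-dimethyl-3,4-dihydro-2H-chromen-6-yl]oxy}(tert-butyl)dimethylsilane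
Product: 15 tert-butyl{[(2R)-2,8-dimethyl-2-[(3E,7E)-4,8,12-trimethyl-6-(phenylsulfonyl)trideca-3,7,11-trien-1-yl]-3,4-dihydro-2H-chromen-6-yl]oxy}dimethylsilane (both C6' epimers), via lithiated geranyl phenyl sulfone 14 (not isolated)
Conditions: n-BuLi, THF, −78 °C; then 11, −78 to −20 °C
Reagents that add atoms: none
Why: Deprotonation next to the sulfone gives a stabilised allylic carbanion that alkylates the primary allylic bromide through its α-carbon (SN2) to form the C5'–C6' bond; the new sulfonyl-bearing stereocentre forms as a mixture, which is irrelevant because the sulfone is removed in step 11.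

Step 11
Reactants: 15 tert-butyl{[(2R)-2,8-dimethyl-2-[(3E,7E)-4,8,12-trimethyl-6-(phenylsulfonyl)trideca-3,7,11-trien-1-yl]-3,4-dihydro-2H-chromen-6-yl]oxy}dimethylsilane
Product: 16 tert-butyl{[(2R)-2,8-dimethyl-2-[(3E,7E)-4,8,12-trimethyltrideca-3,7,11-trien-1-yl]-3,4-dihydro-2H-chromen-6-yl]oxy}dimethylsilane
Conditions: PdCl2(dppp) (5 mol%), LiBHEt3, THF, 0 °C
Reagents that add atoms: none
Why: In this palladium-catalysed reductive desulfonylation of an allylic sulfone, hydride from LiBHEt3 is delivered to the less substituted terminus of the allylpalladium intermediate, a process known to keep both the position and the E geometry of trisubstituted alkenes in polyprenyl chains.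

Step 12
Reactants: 16 tert-butyl{[(2R)-2,8-dimethyl-2-[(3E,7E)-4,8,12-trimethyltrideca-3,7,11-trien-1-yl]-3,4-dihydro-2H-chromen-6-yl]oxy}dimethylsilane
Product: 17 (R)-δ-tocotrienol, (2R)-2,8-dimethyl-2-[(3E,7E)-4,8,12-trimethyltrideca-3,7,11-trien-1-yl]-3,4-dihydro-2H-chromen-6-ol
Conditions: TBAF, THF, 0 °C, Ar; aqueous work-up
Reagents that add atoms: none
Why: Fluoride cleavage of the aryl silyl ether should release the chromanol under conditions that leave the triene untouched.

Step 13
Reactants: 17 (R)-δ-tocotrienol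
Product: 19 (2R)-6-hydroxy-2,8-dimethyl-2-[(3E,7E)-4,8,12-trimethyltrideca-3,7,11-trien-1-yl]-3,4-dihydro-2H-chromene-5-carbaldehyde, via 5-hydroxymethyl chromanol 18 (not isolated)
Conditions: MgCl2, Et3N, (CH2O)n, MeCN, reflux, Ar; then 1 M HCl
Reagents that add atoms: paraformaldehyde (formaldehyde), C=O
Why: In this magnesium-mediated ortho-formylation (Casnati–Skattebøl) the magnesium phenoxide delivers chelated formaldehyde to an ortho carbon and a second formaldehyde oxidises the benzylic alkoxide 18 by hydride transfer; of the two free ortho positions, C5 should react in preference to C7 because the fused dihydropyran ring fixes the higher double-bond character in the C5–C6 bond (Mills–Nixon effect), as in other electrophilic substitutions of 6-chromanols.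

**Compound list**

1 | 4-bromo-3-methylphenol | Cc1cc(O)ccc1Br | starting material
2 | (4-bromo-3-methylphenoxy)tri(propan-2-yl)silane | Cc1cc(O[Si](C(C)C)(C(C)C)C(C)C)ccc1Br | intermediate
3 | (R)-linalool, (3R)-3,7-dimethylocta-1,6-dien-3-ol | CC(C)=CCC[C@](C)(C=C)O | starting material
4 | (3S)-1-(9-borabicyclo[3.3.1]nonan-9-yl)-3,7-dimethyloct-6-en-3-ol (descriptor changes by CIP priority only) | CC(C)=CCC[C@](C)(CCB1C2CCCC1CCC2)O | intermediate (not isolated)
5 | (3R)-3,7-dimethyl-1-{2-methyl-4-[tri(propan-2-yl)silyloxy]phenyl}oct-6-en-3-ol | CC(C)=CCC[C@](C)(CCc1ccc(O[Si](C(C)C)(C(C)C)C(C)C)cc1C)O | intermediate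
6 | 4-[(3R)-3-hydroxy-3,7-dimethyloct-6-en-1-yl]-3-methylphenol | CC(C)=CCC[C@](C)(CCc1ccc(O)cc1C)O | intermediate
7 | (2R)-2,6-dimethyl-2-(4-methylpent-3-en-1-yl)-1-oxaspiro[4.5]deca-6,9-dien-8-one, both C5 epimers | CC(C)=CCC[C@]1(C)CCC2(O1)C(C)=CC(=O)C=C2 | intermediate
8 | (2R)-2,8-dimethyl-2-(4-methylpent-3-en-1-yl)-3,4-dihydro-2H-chromen-6-ol | CC(C)=CCC[C@]1(C)CCc2cc(O)cc(C)c2O1 | intermediate
9 | tert-butyl{[(2R)-2,8-dimethyl-2-(4-methylpent-3-en-1-yl)-3,4-dihydro-2H-chromen-6-yl]oxy}dimethylsilane | CC(C)=CCC[C@]1(C)CCc2cc(O[Si](C)(C)C(C)(C)C)cc(C)c2O1 | intermediate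
10 | (2E)-5-[(2R)-6-{[tert-butyl(dimethyl)silyl]oxy}-2,8-dimethyl-3,4-dihydro-2H-chromen-2-yl]-2-methylpent-2-en-1-ol | OC/C(C)=C/CC[C@]1(C)CCc2cc(O[Si](C)(C)C(C)(C)C)cc(C)c2O1 | intermediate
11 | {[(2R)-2-[(3E)-5-bromo-4-methylpent-3-en-1-yl]-2,8-dimethyl-3,4-dihydro-2H-chromen-6-yl]oxy}(tert-butyl)dimethylsilane | BrC/C(C)=C/CC[C@]1(C)CCc2cc(O[Si](C)(C)C(C)(C)C)cc(C)c2O1 | intermediate
12 | geranyl bromide, (2E)-1-bromo-3,7-dimethylocta-2,6-diene | CC(C)=CCC/C(C)=C/CBr | starting material
13 | geranyl phenyl sulfone, {[(2E)-3,7-dimethylocta-2,6-dien-1-yl]sulfonyl}benzene | CC(C)=CCC/C(C)=C/CS(=O)(=O)c1ccccc1 | intermediate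
14 | α-lithiated geranyl phenyl sulfone | CC(C)=CCC/C(C)=C/C([Li])S(=O)(=O)c1ccccc1 | intermediate (not isolated)
15 | tert-butyl{[(2R)-2,8-dimethyl-2-[(3E,7E)-4,8,12-trimethyl-6-(phenylsulfonyl)trideca-3,7,11-trien-1-yl]-3,4-dihydro-2H-chromen-6-yl]oxy}dimethylsilane, both C6' epimers | CC(C)=CCC/C(C)=C/C(S(=O)(=O)c1ccccc1)C/C(C)=C/CC[C@]1(C)CCc2cc(O[Si](C)(C)C(C)(C)C)cc(C)c2O1 | intermediate
16 | tert-butyl{[(2R)-2,8-dimethyl-2-[(3E,7E)-4,8,12-trimethyltrideca-3,7,11-trien-1-yl]-3,4-dihydro-2H-chromen-6-yl]oxy}dimethylsilane | CC(C)=CCC/C(C)=C/CC/C(C)=C/CC[C@]1(C)CCc2cc(O[Si](C)(C)C(C)(C)C)cc(C)c2O1 | intermediate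
17 | (R)-δ-tocotrienol, (2R)-2,8-dimethyl-2-[(3E,7E)-4,8,12-trimethyltrideca-3,7,11-trien-1-yl]-3,4-dihydro-2H-chromen-6-ol | CC(C)=CCC/C(C)=C/CC/C(C)=C/CC[C@]1(C)CCc2cc(O)cc(C)c2O1 | intermediate
18 | (2R)-5-(hydroxymethyl)-2,8-dimethyl-2-[(3E,7E)-4,8,12-trimethyltrideca-3,7,11-trien-1-yl]-3,4-dihydro-2H-chromen-6-ol (present as its magnesium salt) | CC(C)=CCC/C(C)=C/CC/C(C)=C/CC[C@]1(C)CCc2c(CO)c(O)cc(C)c2O1 | intermediate (not isolated)
19 | (2R)-6-hydroxy-2,8-dimethyl-2-[(3E,7E)-4,8,12-trimethyltrideca-3,7,11-trien-1-yl]-3,4-dihydro-2H-chromene-5-carbaldehyde | CC(C)=CCC/C(C)=C/CC/C(C)=C/CC[C@]1(C)CCc2c(C=O)c(O)cc(C)c2O1 | target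

**Step count**

Total: 13 steps. Longest linear sequence: 12 steps (steps 1 to 8 and 10 to 13, from 4-bromo-3-methylphenol 1). Step 9 is a one-step branch.

**Steps most likely to fail**

1. Step 5 (ring expansion). Three processes could compete with the carbon shift: migration of oxygen in place of carbon, heterolysis of the tertiary O1–C2 bond of the activated spiro ether (with loss of configuration at C2 or elimination), and acid-induced reaction of the side-chain alkene.
The fallback sets out from borane 4, made from 3 as in step 2, and comes back at chromanol 8.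
Purchased 3-bromo-5-methylphenol F1 would be silylated (TIPSCl, imidazole, DMF) to (3-bromo-5-methylphenoxy)tri(propan-2-yl)silane F2. Suzuki coupling of 4 with F2 under the step 2 conditions should give (3R)-3,7-dimethyl-1-{3-methyl-5-[tri(propan-2-yl)silyloxy]phenyl}oct-6-en-3-ol F3. TBAF would then release 3-[(3R)-3-hydroxy-3,7-dimethyloct-6-en-1-yl]-5-methylphenol F4, in which the chain already sits meta to the hydroxyl. Teuber oxidation with ON(SO3K)2 (KH2PO4 buffer, acetone/water) should place oxygen para to the hydroxyl and give 2-[(3R)-3-hydroxy-3,7-dimethyloct-6-en-1-yl]-6-methylcyclohexa-2,5-diene-1,4-dione F5. Reduction with Na2S2O4 gives 2-[(3R)-3-hydroxy-3,7-dimethyloct-6-en-1-yl]-6-methylbenzene-1,4-diol F6. Cyclodehydration (TsOH cat., benzene, 60 °C) should close the chroman to 8. For tocopherol-type hydroquinone carbinols this closure is known to run mainly by attack of the tertiary hydroxyl on the ring carbon of the keto tautomer with loss of the ring oxygen, so retention at the carbinol carbon is expected.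

2. Step 7 (allylic oxidation). The oxidation may stall at low conversion, run on to the enal, attack the allylic CH2 or the Z-methyl, or damage the electron-rich aryl silyl ether.
The fallback sets out from 9 and comes back at 10.
Lemieux–Johnson cleavage of the single alkene of 9 (OsO4 cat., NaIO4, 2,6-lutidine, dioxane/water) should give 3-[(2S)-6-{[tert-butyl(dimethyl)silyl]oxy}-2,8-dimethyl-3,4-dihydro-2H-chromen-2-yl]propanal F7 (same geometry at C2; the descriptor changes by CIP priority only). Wittig olefination with the stabilised ylide ethyl 2-(triphenylphosphoranylidene)propanoate (CH2Cl2, rt) should give the E-configured ethyl (2E)-5-[(2R)-6-{[tert-butyl(dimethyl)silyl]oxy}-2,8-dimethyl-3,4-dihydro-2H-chromen-2-yl]-2-methylpent-2-enoate F8. Reduction with i-Bu2AlH (CH2Cl2, −78 °C) then gives allylic alcohol 10.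

3. Step 13 (formylation). Formaldehyde may attack C7 in place of C5, the magnesium chromanolate may be oxidised during prolonged heating in base, or the reaction may stop at the hydroxymethyl stage with diarylmethane formation.
The fallback sets out from 17 and comes back at 19.
Heating 17 with PhB(OH)2, (CH2O)n and propanoic acid (cat.) in toluene with removal of water should give, by boronate-templated ortho-hydroxymethylation under non-basic conditions, the 2-phenyl-4H-1,3,2-dioxaborin fused across C5–C6 of (R)-δ-tocotrienol F9 (C5–CH2–O–B(Ph)–O–C6). Any C7 isomer would be separated at this non-polar stage. Transesterification with propane-1,3-diol would release 18, here isolated, and MnO2 (CH2Cl2, rt) should oxidise the ortho-hydroxybenzylic alcohol selectively to 19.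

**Further compounds**

F1 | step 5 | 3-bromo-5-methylphenol (purchased) | Cc1cc(O)cc(Br)c1
F2 | step 5 | (3-bromo-5-methylphenoxy)tri(propan-2-yl)silane | Cc1cc(O[Si](C(C)C)(C(C)C)C(C)C)cc(Br)c1
F3 | step 5 | (3R)-3,7-dimethyl-1-{3-methyl-5-[tri(propan-2-yl)silyloxy]phenyl}oct-6-en-3-ol | CC(C)=CCC[C@](C)(CCc1cc(C)cc(O[Si](C(C)C)(C(C)C)C(C)C)c1)O
F4 | step 5 | 3-[(3R)-3-hydroxy-3,7-dimethyloct-6-en-1-yl]-5-methylphenol | CC(C)=CCC[C@](C)(CCc1cc(C)cc(O)c1)O
F5 | step 5 | 2-[(3R)-3-hydroxy-3,7-dimethyloct-6-en-1-yl]-6-methylcyclohexa-2,5-diene-1,4-dione | CC(C)=CCC[C@](C)(CCC1=CC(=O)C=C(C)C1=O)O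
F6 | step 5 | 2-[(3R)-3-hydroxy-3,7-dimethyloct-6-en-1-yl]-6-methylbenzene-1,4-diol | CC(C)=CCC[C@](C)(CCc1cc(O)cc(C)c1O)O
F7 | step 7 | 3-[(2S)-6-{[tert-butyl(dimethyl)silyl]oxy}-2,8-dimethyl-3,4-dihydro-2H-chromen-2-yl]propanal | O=CCC[C@]1(C)CCc2cc(O[Si](C)(C)C(C)(C)C)cc(C)c2O1
F8 | step 7 | ethyl (2E)-5-[(2R)-6-{[tert-butyl(dimethyl)silyl]oxy}-2,8-dimethyl-3,4-dihydro-2H-chromen-2-yl]-2-methylpent-2-enoate | CCOC(=O)/C(C)=C/CC[C@]1(C)CCc2cc(O[Si](C)(C)C(C)(C)C)cc(C)c2O1
F9 | step 13 | 2-phenyl-4H-1,3,2-dioxaborin fused across C5–C6 of (R)-δ-tocotrienol (C5–CH2–O–B(Ph)–O–C6) | CC(C)=CCC/C(C)=C/CC/C(C)=C/CC[C@]1(C)CCc2c3COB(c4ccccc4)Oc3cc(C)c2O1
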